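**Plan**

1. Retrosynthesis: remove the six O‑benzyl groups; take the carbinol C–OH back to C–B(pin); cut the chain bond P3–P4 (carbinol carbon to the CH2 leading to the side‑chain catechol ring) into an α‑chloroboronate and a homobenzylic zinc reagent; cut P2–P3 into an acetate enolate and Cl2CH–Bpin; cut the ester C–O bond back to tetra‑O‑benzyl‑(+)‑catechin.
2. Forward: no ring is made. The chroman ring system is taken intact from (+)‑catechin and the chain grows outward from the flavan C3–O: acetate (P1–P2), then P3 by Matteson homologation, then P4–P5–aryl by nickel‑catalysed alkyl–alkyl coupling, then B→OH, then global debenzylation.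
3. Enabling feature: P3 is a secondary carbinol carbon flanked by two CH2 groups and 1,3 to the ester carbonyl P1. Carried as C(Cl)–Bpin it gives a boron‑stabilised radical, so both epimers funnel into one configuration while the bond to P4 forms, and the boron is the latent hydroxyl.
4. Stereochemistry: C2 (R) and C3 (S) of the pyran ring come from (+)‑catechin and are never touched. P3 (S) is set in the key step by the chiral diamine–nickel catalyst and kept through the B→O oxidation, which proceeds with retention.

Key step: step 6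

Remark: the SMILES defines a 2,3‑trans flavan‑3‑ol of (2R,3S) configuration, which is that of (+)‑catechin, and an (S) side‑chain carbinol; the route is built for exactly this isomer. Chain atoms are called P1 (ester C=O) to P5 (benzylic CH2).

**Route**

Step 1
Reactants: 1 (+)-catechin; 2 benzyl bromide
Product: 3 5,7,3′,4′-tetra-O-benzyl-(+)-catechin
Conditions: BnBr (4.4 equiv), K2CO3, DMF, 0 °C → rt, N2
Reagents that add atoms: benzyl bromide, BrCc1ccccc1
Why: Williamson etherification; K2CO3 deprotonates only the four phenols, so the secondary C3–OH stays free and the low temperature should limit C‑benzylation and epimerisation at C2.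

Step 2
Reactants: 3 5,7,3′,4′-tetra-O-benzyl-(+)-catechin; 4 acetic anhydride
Product: 5 5,7,3′,4′-tetra-O-benzyl-(+)-catechin 3-O-acetate
Conditions: Ac2O, pyridine, DMAP (cat.), rt
Reagents that add atoms: acetic anhydride, CC(=O)OC(C)=O
Why: DMAP‑catalysed acyl transfer to the hindered secondary alcohol (Steglich‑type acylation); no stereocentre is involved.

Step 3
Reactants: 5 5,7,3′,4′-tetra-O-benzyl-(+)-catechin 3-O-acetate; 6 2-(dichloromethyl)-4,4,5,5-tetramethyl-1,3,2-dioxaborolane
Product: 9 tetra-O-benzylcatechin 3-O-[3-chloro-3-(pinacolboryl)propanoate] (both P3 epimers), via lithium enolate 7 (not isolated), via lithium borate complex 8 (not isolated)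
Conditions: LDA (commercial solution, 1.05 equiv), THF, −78 °C; then 6, −78 °C → rt
Reagents that add atoms: 2-(dichloromethyl)-4,4,5,5-tetramethyl-1,3,2-dioxaborolane, ClC(Cl)B1OC(C)(C)C(C)(C)O1
Why: Matteson homologation; the ester enolate adds through carbon to boron and the borate undergoes 1,2‑migration of the CH2CO2R group with loss of one chloride, forming P2–P3 and leaving the second chloride for step 6, and the epimeric mixture at P3 is acceptable because step 6 is stereoconvergent.

Step 4
Reactants: 10 2-[3,4-bis(benzyloxy)phenyl]ethanol; 11 carbon tetrabromide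
Product: 12 4-(2-bromoethyl)-1,2-bis(benzyloxy)benzene
Conditions: CBr4, PPh3, CH2Cl2, 0 °C
Reagents that add atoms: carbon tetrabromide, BrC(Br)(Br)Br
Why: Appel reaction; bromide displaces the alkoxyphosphonium group at the primary carbon by SN2 and the benzyl ethers are inert.

Step 5
Reactants: 12 4-(2-bromoethyl)-1,2-bis(benzyloxy)benzene; 13 zinc
Product: 14 {2-[3,4-bis(benzyloxy)phenyl]ethyl}zinc bromide (titrated DMA solution)
Conditions: Zn dust, I2 (5 mol %), DMA, 80 °C
Reagents that add atoms: zinc, [Zn]
Why: direct oxidative insertion of iodine‑activated zinc into a primary alkyl bromide in a polar aprotic solvent; aryl benzyl ethers are tolerated and the solution is used as such.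

Step 6
Reactants: 9 tetra-O-benzylcatechin 3-O-[3-chloro-3-(pinacolboryl)propanoate]; 14 {2-[3,4-bis(benzyloxy)phenyl]ethyl}zinc bromide
Product: 15 tetra-O-benzylcatechin 3-O-[(3S)-5-(3,4-bis(benzyloxy)phenyl)-3-(pinacolboryl)pentanoate]
Conditions: NiBr2·diglyme (10 mol %), chiral N,N′-dimethyl-1,2-diphenylethane-1,2-diamine (13 mol %, the antipode that delivers 3S, assigned on a model α-chloroboronate), 14 (1.8 equiv), THF/DMA, 0 °C
Reagents that add atoms: none
Why: Transmetalation of 14 to the diamine–nickel centre gives an alkylnickel species that abstracts chlorine from either P3 epimer of 9, so both converge on one planar α‑boryl radical at P3 (stabilised by the vacant p orbital on boron); capture of this radical by the chiral alkylnickel complex and reductive elimination from Ni(III) forms the P3–P4 bond. The closest known reaction type is the nickel/chiral‑diamine enantioconvergent Negishi alkyl–alkyl coupling of racemic α‑chloroboronic esters with alkylzinc halides. No ring is closed. The new stereocentre P3 is controlled by the ligand on nickel, not by the flavan, whose nearest stereocentre (C3) lies four bonds away, so the epimeric mixture should converge on the (S)‑boronate. The step needs reaction at C–Cl in preference to the ester and benzyl ethers, which the low nucleophilicity and basicity of RZnBr secures. It also needs coupling to outrun β‑hydride elimination and loss of HCl to the β‑borylacrylate, which the non‑basic medium, 0 °C and fast reductive elimination should secure.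

Step 7
Reactants: 15 tetra-O-benzylcatechin 3-O-[(3S)-5-(3,4-bis(benzyloxy)phenyl)-3-(pinacolboryl)pentanoate]; 16 sodium perborate (used as the tetrahydrate)
Product: 17 tetra-O-benzylcatechin 3-O-[(3S)-5-(3,4-bis(benzyloxy)phenyl)-3-hydroxypentanoate]
Conditions: NaBO3·4H2O, THF/H2O 1:1, rt
Reagents that add atoms: sodium perborate, [Na+].[Na+].O[B-]1(O)OO[B-](O)(O)OO1
Why: oxidation of the C–B bond; peroxide adds to boron and carbon migrates from B to O with retention, so (S)‑C–B becomes (S)‑C–OH, and the near‑neutral conditions should spare the ester and avoid retro‑aldol cleavage or dehydration.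

Step 8
Reactants: 17 tetra-O-benzylcatechin 3-O-[(3S)-5-(3,4-bis(benzyloxy)phenyl)-3-hydroxypentanoate]
Product: 18 phylloflavan
Conditions: H2 (1 atm), 20% Pd(OH)2/C, THF/MeOH 1:1, rt
Reagents that add atoms: none
Why: catalytic hydrogenolysis of the six aryl benzyl ethers over Pearlman's catalyst; the ester, the secondary alcohol and the cyclic benzylic C2–O1 ether are expected to survive if the reaction is stopped after uptake of six equivalents, and no stereocentre is touched.

**Compound list**

1 | (+)-catechin | O[C@H]1Cc2c(O)cc(O)cc2O[C@@H]1c1ccc(O)c(O)c1 | starting material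
2 | benzyl bromide | BrCc1ccccc1 | starting material
3 | 5,7,3′,4′-tetra-O-benzyl-(+)-catechin, (2R,3S) | O[C@H]1Cc2c(OCc3ccccc3)cc(OCc3ccccc3)cc2O[C@@H]1c1ccc(OCc2ccccc2)c(OCc2ccccc2)c1 | intermediate
4 | acetic anhydride | CC(=O)OC(C)=O | starting material
5 | 5,7,3′,4′-tetra-O-benzyl-(+)-catechin 3-O-acetate | CC(=O)O[C@H]1Cc2c(OCc3ccccc3)cc(OCc3ccccc3)cc2O[C@@H]1c1ccc(OCc2ccccc2)c(OCc2ccccc2)c1 | intermediate
6 | 2-(dichloromethyl)-4,4,5,5-tetramethyl-1,3,2-dioxaborolane | ClC(Cl)B1OC(C)(C)C(C)(C)O1 | starting material
7 | lithium enolate of 5 | [Li+].C=C([O-])O[C@H]1Cc2c(OCc3ccccc3)cc(OCc3ccccc3)cc2O[C@@H]1c1ccc(OCc2ccccc2)c(OCc2ccccc2)c1 | intermediate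
8 | lithium borate complex of 7 and 6 | [Li+].ClC(Cl)[B-]1(CC(=O)O[C@H]2Cc3c(OCc4ccccc4)cc(OCc4ccccc4)cc3O[C@@H]2c2ccc(OCc3ccccc3)c(OCc3ccccc3)c2)OC(C)(C)C(C)(C)O1 | intermediate
9 | tetra-O-benzylcatechin 3-O-[3-chloro-3-(pinacolboryl)propanoate], both P3 epimers | O=C(CC(Cl)B1OC(C)(C)C(C)(C)O1)O[C@H]1Cc2c(OCc3ccccc3)cc(OCc3ccccc3)cc2O[C@@H]1c1ccc(OCc2ccccc2)c(OCc2ccccc2)c1 | intermediate
10 | 2-[3,4-bis(benzyloxy)phenyl]ethanol | OCCc1ccc(OCc2ccccc2)c(OCc2ccccc2)c1 | starting material
11 | carbon tetrabromide | BrC(Br)(Br)Br | starting material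
12 | 4-(2-bromoethyl)-1,2-bis(benzyloxy)benzene | BrCCc1ccc(OCc2ccccc2)c(OCc2ccccc2)c1 | intermediate
13 | zinc | [Zn] | starting material
14 | {2-[3,4-bis(benzyloxy)phenyl]ethyl}zinc bromide | Br[Zn]CCc1ccc(OCc2ccccc2)c(OCc2ccccc2)c1 | intermediate
15 | tetra-O-benzylcatechin 3-O-[(3S)-5-(3,4-bis(benzyloxy)phenyl)-3-(pinacolboryl)pentanoate] | O=C(C[C@@H](B1OC(C)(C)C(C)(C)O1)CCc1ccc(OCc2ccccc2)c(OCc2ccccc2)c1)O[C@H]1Cc2c(OCc3ccccc3)cc(OCc3ccccc3)cc2O[C@@H]1c1ccc(OCc2ccccc2)c(OCc2ccccc2)c1 | intermediate
16 | sodium perborate | [Na+].[Na+].O[B-]1(O)OO[B-](O)(O)OO1 | starting material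
17 | tetra-O-benzylcatechin 3-O-[(3S)-5-(3,4-bis(benzyloxy)phenyl)-3-hydroxypentanoate] | O=C(C[C@@H](O)CCc1ccc(OCc2ccccc2)c(OCc2ccccc2)c1)O[C@H]1Cc2c(OCc3ccccc3)cc(OCc3ccccc3)cc2O[C@@H]1c1ccc(OCc2ccccc2)c(OCc2ccccc2)c1 | intermediate
18 | phylloflavan, (2R,3S)-2-(3,4-dihydroxyphenyl)-5,7-dihydroxychroman-3-yl (3S)-5-(3,4-dihydroxyphenyl)-3-hydroxypentanoate | O=C(C[C@@H](O)CCc1ccc(O)c(O)c1)O[C@H]1Cc2c(O)cc(O)cc2O[C@@H]1c1ccc(O)c(O)c1 | target

**Step count and risks**

Total steps: 8. Longest linear sequence: 6 steps (1, 2, 3, 6, 7, 8); steps 4 and 5 form the side branch.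

Steps most likely to fail:

1. Step 6. The alkylnickel intermediate may undergo β‑hydride elimination, 9 may lose HCl to the β‑borylacrylate, the zinc reagent may homocouple, or catalyst control over the radical capture may be incomplete so that P3 is formed with poor facial selectivity. The fallback sets out from 3 and 14 and comes back at 15, forming the same bond as a C(sp2)–C(sp3) bond. Alcohol 3 is esterified with commercial (E)-3-iodoacrylic acid (DCC, cat. DMAP, CH2Cl2, 0 °C) to give tetra-O-benzylcatechin 3-O-[(E)-3-iodoacrylate] F1. Palladium‑catalysed Negishi coupling of F1 with 14 (PdCl2(dppf), THF, rt) should give tetra-O-benzylcatechin 3-O-[(E)-5-(3,4-bis(benzyloxy)phenyl)pent-2-enoate] F2. Copper‑catalysed asymmetric conjugate borylation of F2 (B2pin2, CuCl, NaOtBu, the Josiphos antipode that gives 3S, MeOH, THF) then installs the C–B stereocentre and returns 15.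

2. Step 3. Proton transfer between enolate or borate and the product may be followed by E1cB loss of chloride, and the 1,2‑migration of the electron‑poor α‑ester carbon may be slow, so that the borate reverts or adds twice. The fallback sets out from 6 and 3 and comes back at 9; it carries out the homologation on a simple ester and makes the flavan ester bond afterwards. tert‑Butyl acetate is deprotonated with LDA (THF, −78 °C) to the lithium enolate of tert-butyl acetate F3. F3 adds to 6 to give the lithium borate complex F4, which rearranges on warming to tert-butyl 3-chloro-3-(pinacolboryl)propanoate F5. Cleavage of the tert‑butyl ester (TFA, CH2Cl2, 0 °C) gives 3-chloro-3-(pinacolboryl)propanoic acid F6. Carbodiimide esterification of 3 with F6 (DIC, cat. DMAP, CH2Cl2, 0 °C) then gives 9.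

3. Step 8. Hydrogenolysis may stop before all six benzyl groups are removed, or go on to cleave the benzylic C2–O1 bond of the pyran ring, and the free hexaphenol may oxidise in air during isolation. The fallback sets out from 17 and comes back at 18. The benzyl groups are removed by Lewis‑acid cleavage with a cation scavenger (BCl3, pentamethylbenzene, CH2Cl2, −78 °C, then MeOH quench); this fallback makes no further compound (F0).

Further compounds
F1 | step 6 | tetra-O-benzylcatechin 3-O-[(E)-3-iodoacrylate] | O=C(/C=C/I)O[C@H]1Cc2c(OCc3ccccc3)cc(OCc3ccccc3)cc2O[C@@H]1c1ccc(OCc2ccccc2)c(OCc2ccccc2)c1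
F2 | step 6 | tetra-O-benzylcatechin 3-O-[(E)-5-(3,4-bis(benzyloxy)phenyl)pent-2-enoate] | O=C(/C=C/CCc1ccc(OCc2ccccc2)c(OCc2ccccc2)c1)O[C@H]1Cc2c(OCc3ccccc3)cc(OCc3ccccc3)cc2O[C@@H]1c1ccc(OCc2ccccc2)c(OCc2ccccc2)c1
F3 | step 3 | lithium enolate of tert-butyl acetate | [Li+].C=C([O-])OC(C)(C)C
F4 | step 3 | lithium borate complex of F3 and 6 | [Li+].CC(C)(C)OC(=O)C[B-]1(C(Cl)Cl)OC(C)(C)C(C)(C)O1
F5 | step 3 | tert-butyl 3-chloro-3-(pinacolboryl)propanoate | CC(C)(C)OC(=O)CC(Cl)B1OC(C)(C)C(C)(C)O1
F6 | step 3 | 3-chloro-3-(pinacolboryl)propanoic acid | OC(=O)CC(Cl)B1OC(C)(C)C(C)(C)O1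
F0 | step 8 | none | none
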